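**Retrosynthetic overview**

- The target is reached by global hydrogenolysis of its tris-benzyl ether. The chain is numbered from the benzylic carbon C1; C2 is the carbinol. The C9–C10 bond is cut by a nickel-electrocatalytic doubly decarboxylative C(sp3)–C(sp3) coupling of two N-acyloxyphthalimides. One comes from nonanoic acid (C10–C17), the other from a 10-aryl-9-benzyloxydecanoic acid (C1–C9). Both carboxyl groups are traceless activating groups lost as CO2 in the coupling itself.
- Enabling feature: C9 and C10 are plain CH2 carbons in the middle of the unbranched C3–C17 polymethylene chain. Seven CH2 groups (C3–C9) separate the cut from the C2 carbinol stereocentre and the resorcinol ring. Both ends are therefore ordinary primary fatty-acid radicals with no β-leaving group, no cyclisation partner and no stereochemical consequence.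
- The aryl acid is made by forming the C1–aryl bond: copper-catalysed opening of an (R)-terminal epoxide by a 3,5-bis(benzyloxy)phenyl Grignard reagent. The C2 configuration comes from hydrolytic kinetic resolution of the epoxide of methyl dec-9-enoate.
- Rings: the benzene ring is bought as the dibenzyl ether of 5-bromoresorcinol and is never built. The only ring formed is the temporary oxirane (step 1), opened in step 3.

Key step: step 7

Remark on the chemistry: the carbinol carbon of the target is (R) (OH > CH2Ar > CH2-alkyl > H); methyl dec-9-enoate, 1,3-bis(benzyloxy)-5-bromobenzene and nonanoic acid are taken as purchasable.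

**Route**

Step 1
Reactants: 1 methyl dec-9-enoate
Product: 2 rac-methyl 8-(oxiran-2-yl)octanoate
Conditions: mCPBA (1.3 equiv), CH2Cl2, 0 °C → rt
Reagents that add atoms: 3-chloroperoxybenzoic acid (mCPBA) OOC(=O)c1cccc(Cl)c1
Why: Prilezhaev epoxidation of the isolated terminal alkene by the peracid should proceed cleanly, the methyl ester being inert, and gives the racemic oxirane by design.

Step 2
Reactants: 2 rac-methyl 8-(oxiran-2-yl)octanoate
Product: 3 methyl 8-[(2R)-oxiran-2-yl]octanoate
Conditions: (R,R)-(salen)Co(III)OAc (0.5 mol%; the catalyst antipode that hydrolyses the (S)-epoxide), H2O (0.55 equiv), minimal THF, 0 °C → rt; epoxide separated from the diol by chromatography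
Reagents that add atoms: none
Why: Jacobsen hydrolytic kinetic resolution of a terminal aliphatic epoxide, in which cooperative bimetallic (salen)Co catalysis should hydrolyse the (S)-enantiomer selectively and leave the (R)-epoxide that fixes the future C2 stereocentre in high ee.

Step 3
Reactants: 3 methyl 8-[(2R)-oxiran-2-yl]octanoate; 4 1,3-bis(benzyloxy)-5-bromobenzene
Product: 6 methyl (9R)-10-[3,5-bis(benzyloxy)phenyl]-9-hydroxydecanoate, via arylmagnesium bromide 5 (not isolated)
Conditions: 4, Mg, THF, 50 °C; then CuI (10 mol%), 3, THF, −40 → −20 °C; cold 1 M HCl quench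
Reagents that add atoms: none
Why: Copper-catalysed SN2 ring opening of a terminal epoxide by an aryl Grignard reagent occurs at the unsubstituted CH2, so the C–O bond at the stereocentre is untouched and the (R) configuration is retained, and at −40 °C this opening should outrun addition to the remote methyl ester.

Step 4
Reactants: 6 methyl (9R)-10-[3,5-bis(benzyloxy)phenyl]-9-hydroxydecanoate
Product: 8 (9R)-9-(benzyloxy)-10-[3,5-bis(benzyloxy)phenyl]decanoic acid, via benzyl ether methyl ester 7 (not isolated)
Conditions: NaH (1.3 equiv), BnBr (1.4 equiv), Bu4NI (cat.), THF/DMF, 0 °C → rt; then LiOH·H2O (5 equiv), MeOH/H2O, 50 °C; 1 M HCl to pH 3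
Reagents that add atoms: benzyl bromide BrCc1ccccc1; lithium hydroxide [Li+].[OH-]
Why: Williamson etherification of the secondary alkoxide followed in the same pot by ester saponification should converge any ester exchanged under the basic alkylation on the same acid, and no bond to the stereocentre is broken.

Step 5
Reactants: 8 (9R)-9-(benzyloxy)-10-[3,5-bis(benzyloxy)phenyl]decanoic acid
Product: 9 1,3-dioxoisoindolin-2-yl (9R)-9-(benzyloxy)-10-[3,5-bis(benzyloxy)phenyl]decanoate
Conditions: N-hydroxyphthalimide (1.1 equiv), DIC (1.1 equiv), DMAP (5 mol%), CH2Cl2, rt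
Reagents that add atoms: N-hydroxyphthalimide O=C1c2ccccc2C(=O)N1O
Why: Carbodiimide (Steglich-type) esterification of the acid with N-hydroxyphthalimide should give the redox-active ester, the benzyl ethers being inert.

Step 6
Reactants: 10 nonanoic acid
Product: 11 1,3-dioxoisoindolin-2-yl nonanoate
Conditions: N-hydroxyphthalimide (1.1 equiv), DIC (1.1 equiv), DMAP (5 mol%), CH2Cl2, rt
Reagents that add atoms: N-hydroxyphthalimide O=C1c2ccccc2C(=O)N1O
Why: The same carbodiimide esterification turns cheap nonanoic acid into the second redox-active ester, the precursor of the octyl radical.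

Step 7
Reactants: 9 1,3-dioxoisoindolin-2-yl (9R)-9-(benzyloxy)-10-[3,5-bis(benzyloxy)phenyl]decanoate; 11 1,3-dioxoisoindolin-2-yl nonanoate
Product: 12 1,3-bis(benzyloxy)-5-[(2R)-2-(benzyloxy)heptadecyl]benzene
Conditions: 11 (3 equiv), NiCl2·6H2O (20 mol%), 2,2':6',2''-terpyridine (20 mol%), AgNO3 (0.3 equiv), Mg anode / RVC cathode, undivided cell, constant current, NMP, rt; then 1 M HCl work-up
Reagents that add atoms: none
Why: Cathodic reduction gives a low-valent Ni–terpyridine species that transfers an electron to each N-acyloxyphthalimide, whose radical anions fragment to phthalimide anion, CO2 and the primary alkyl radicals (octyl from 11, the C9 radical from 9); successive capture at nickel gives a dialkylnickel(III) intermediate whose reductive elimination forms the C9–C10 σ-bond, while the Mg anode supplies the electrons and silver deposited on the cathode from AgNO3 moderates direct over-reduction of the esters. The closest known reaction type is the nickel-electrocatalytic doubly decarboxylative C(sp3)–C(sp3) cross-coupling of two redox-active esters, the reductive counterpart of mixed Kolbe electrolysis, which is established for primary–primary pairs. No ring is closed and no stereocentre is created; the C2 stereocentre lies seven CH2 groups from the radical site and is not touched. The selectivity needed is cross- over homo-coupling, which for two unbiased primary radicals is essentially statistical and is secured by using cheap 11 in threefold excess so that 9 is consumed mainly in the cross-product, the by-product hexadecane being easily separated from the far more polar tris-benzyl ether. The reductive mode is chosen because the electron-rich 3,5-dialkoxyphenyl ring of 9 would be oxidised at the anode potential of a classical Kolbe coupling, and the C9 radical has no β-heteroatom to eliminate and no unsaturation within reach for cyclisation.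

Step 8
Reactants: 12 1,3-bis(benzyloxy)-5-[(2R)-2-(benzyloxy)heptadecyl]benzene
Product: 13 5-[(2R)-2-hydroxyheptadecyl]benzene-1,3-diol
Conditions: H2 (1 atm), 20% Pd(OH)2/C, EtOAc/MeOH, rt
Reagents that add atoms: none
Why: Catalytic hydrogenolysis should cleave the two aryl benzyl ethers and the secondary alkyl benzyl ether in one operation, and because the C2–O bond is homobenzylic and not benzylic the carbinol and its (R) configuration survive.

**Compound list**

1 | methyl dec-9-enoate | C=CCCCCCCCC(=O)OC | starting material
2 | rac-methyl 8-(oxiran-2-yl)octanoate | COC(=O)CCCCCCCC1CO1 | intermediate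
3 | methyl 8-[(2R)-oxiran-2-yl]octanoate | COC(=O)CCCCCCC[C@@H]1CO1 | intermediate
4 | 1,3-bis(benzyloxy)-5-bromobenzene | Brc1cc(OCc2ccccc2)cc(OCc2ccccc2)c1 | starting material
5 | [3,5-bis(benzyloxy)phenyl]magnesium bromide | Br[Mg]c1cc(OCc2ccccc2)cc(OCc2ccccc2)c1 | intermediate
6 | methyl (9R)-10-[3,5-bis(benzyloxy)phenyl]-9-hydroxydecanoate | COC(=O)CCCCCCC[C@@H](O)Cc1cc(OCc2ccccc2)cc(OCc2ccccc2)c1 | intermediate
7 | methyl (9R)-9-(benzyloxy)-10-[3,5-bis(benzyloxy)phenyl]decanoate | COC(=O)CCCCCCC[C@@H](OCc1ccccc1)Cc1cc(OCc2ccccc2)cc(OCc2ccccc2)c1 | intermediate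
8 | (9R)-9-(benzyloxy)-10-[3,5-bis(benzyloxy)phenyl]decanoic acid | OC(=O)CCCCCCC[C@@H](OCc1ccccc1)Cc1cc(OCc2ccccc2)cc(OCc2ccccc2)c1 | intermediate
9 | 1,3-dioxoisoindolin-2-yl (9R)-9-(benzyloxy)-10-[3,5-bis(benzyloxy)phenyl]decanoate | O=C(CCCCCCC[C@@H](OCc1ccccc1)Cc1cc(OCc2ccccc2)cc(OCc2ccccc2)c1)ON1C(=O)c2ccccc2C1=O | intermediate
10 | nonanoic acid | CCCCCCCCC(=O)O | starting material
11 | 1,3-dioxoisoindolin-2-yl nonanoate | CCCCCCCCC(=O)ON1C(=O)c2ccccc2C1=O | intermediate
12 | 1,3-bis(benzyloxy)-5-[(2R)-2-(benzyloxy)heptadecyl]benzene | CCCCCCCCCCCCCCC[C@@H](OCc1ccccc1)Cc1cc(OCc2ccccc2)cc(OCc2ccccc2)c1 | intermediate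
13 | 5-[(2R)-2-hydroxyheptadecyl]benzene-1,3-diol | CCCCCCCCCCCCCCC[C@@H](O)Cc1cc(O)cc(O)c1 | target

**Summary and risks**

Total step count: 8. Longest linear sequence: 7 steps (1 → 2 → 3 → 4 → 5 → 7 → 8); step 6 is a one-step side branch.

Steps most likely to fail:

Step 7. The two primary radicals are sorted at nickel without bias, so homocoupling of either partner and premature reduction of the C9 radical (hydrodecarboxylation) may leave little cross-product, and passivation of the magnesium anode may stall the electrolysis. The fallback sets out from 9 and comes back to the route at 12, forming the same C9–C10 bond by a nickel-catalysed decarboxylative alkyl–alkyl Negishi coupling. Octylmagnesium bromide and ZnCl2 (2:1, THF) give dioctylzinc F1. This is combined with 9 in the presence of NiCl2·glyme (20 mol%) and 4,4'-di-tert-butyl-2,2'-bipyridine (40 mol%) in THF/DMF at rt. Only 9 is then a radical precursor and the octyl group arrives by transmetalation, so the coupling is no longer statistical.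

Step 3. Addition of the aryl Grignard reagent to the methyl ester, and bromide opening of the epoxide by magnesium bromide, may compete with the desired copper-mediated opening. The fallback sets out from 3 and 4 and comes back at 6 without any carbanionic reagent, by a nickel-catalysed reductive cross-electrophile coupling of the aryl bromide with the epoxide under iodide co-catalysis: NiCl2·glyme (10 mol%), 2,2'-bipyridine (10 mol%), NaI (25 mol%), Et3N·HCl (1 equiv), Mn powder (2 equiv), DMPU, rt. Iodide opens the oxirane at its CH2 terminus to the iodohydrin methyl (9R)-9-hydroxy-10-iododecanoate F2, which is not isolated. Its primary C–I bond is then arylated at nickel, so the carbinol stereocentre is never involved and the ester is not at risk.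

Step 4. O-Alkylation of the hindered secondary alkoxide may be slow enough that it attacks the methyl ester of a second molecule (transesterification or Claisen-type condensation), so part of the material would reach the saponification stage unbenzylated. The fallback sets out from 6 and comes back at 13, replacing the basic benzylation by a silyl protecting group with its own endgame:
- TBSCl and imidazole in DMF should give methyl (9R)-10-[3,5-bis(benzyloxy)phenyl]-9-[(tert-butyldimethylsilyl)oxy]decanoate F3.
- LiOH in THF/MeOH/H2O should give the corresponding acid, (9R)-10-[3,5-bis(benzyloxy)phenyl]-9-[(tert-butyldimethylsilyl)oxy]decanoic acid F4.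
- N-Hydroxyphthalimide and DIC should give its redox-active ester, 1,3-dioxoisoindolin-2-yl (9R)-10-[3,5-bis(benzyloxy)phenyl]-9-[(tert-butyldimethylsilyl)oxy]decanoate F5.
- Coupling with 11 under the conditions of step 7 should give 1,3-bis(benzyloxy)-5-[(2R)-2-[(tert-butyldimethylsilyl)oxy]heptadecyl]benzene F6.
- TBAF in THF should give (2R)-1-[3,5-bis(benzyloxy)phenyl]heptadecan-2-ol F7.
- Hydrogenolysis (H2, Pd/C, EtOAc/MeOH) then delivers 13.

Further compounds
F1 | step 7 | dioctylzinc | CCCCCCCC[Zn]CCCCCCCC
F2 | step 3 | methyl (9R)-9-hydroxy-10-iododecanoate | COC(=O)CCCCCCC[C@@H](O)CI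
F3 | step 4 | methyl (9R)-10-[3,5-bis(benzyloxy)phenyl]-9-[(tert-butyldimethylsilyl)oxy]decanoate | COC(=O)CCCCCCC[C@@H](O[Si](C)(C)C(C)(C)C)Cc1cc(OCc2ccccc2)cc(OCc2ccccc2)c1
F4 | step 4 | (9R)-10-[3,5-bis(benzyloxy)phenyl]-9-[(tert-butyldimethylsilyl)oxy]decanoic acid | OC(=O)CCCCCCC[C@@H](O[Si](C)(C)C(C)(C)C)Cc1cc(OCc2ccccc2)cc(OCc2ccccc2)c1
F5 | step 4 | 1,3-dioxoisoindolin-2-yl (9R)-10-[3,5-bis(benzyloxy)phenyl]-9-[(tert-butyldimethylsilyl)oxy]decanoate | O=C(CCCCCCC[C@@H](O[Si](C)(C)C(C)(C)C)Cc1cc(OCc2ccccc2)cc(OCc2ccccc2)c1)ON1C(=O)c2ccccc2C1=O
F6 | step 4 | 1,3-bis(benzyloxy)-5-[(2R)-2-[(tert-butyldimethylsilyl)oxy]heptadecyl]benzene | CCCCCCCCCCCCCCC[C@@H](O[Si](C)(C)C(C)(C)C)Cc1cc(OCc2ccccc2)cc(OCc2ccccc2)c1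
F7 | step 4 | (2R)-1-[3,5-bis(benzyloxy)phenyl]heptadecan-2-ol | CCCCCCCCCCCCCCC[C@@H](O)Cc1cc(OCc2ccccc2)cc(OCc2ccccc2)c1
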